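**Assumptions:** 1, 5 and 13 are taken as commercial. Hydroazulene locants: C1 = quaternary/carbinol carbon, C3a and C8a = ring-fusion carbons, C4 = CMe2, C8 = C=O or C=CH2. "C8" and "C14" (aplyviolene numbering) are the quaternary carbon and the adjacent methine of the lactone unit. Intermediates whose configuration at one centre does not matter are drawn as the expected major epimer or left unspecified, as noted.

## Retrosynthetic overview

1. Aplyviolene 22 ⇐ lactol 21 ⇐ aldehyde-acid 20. The dioxabicyclo[3.2.1]octanone is formed last; until then the lactone unit is carried as a cyclopentanone whose C1–C2 bond is cut late.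
2. Key step: instead of building the quaternary carbon by stepwise enolate/Michael chemistry, one photoredox Giese coupling of the tertiary C8 radical (from oxalate 12) with enantiopure α-chloroenone 16 makes the C8–C14 bond and both stereocentres at once.
3. 12 ⇐ cis-hydroazulene built seven-membered ring first (ring expansion to enone 4), then Cu-catalysed asymmetric conjugate addition, Au(I) Conia-ene closure of the cyclopentane, hydration and methylenation.
4. 16 ⇐ (R)-4-silyloxycyclopentenone 13 by radical dioxolanylation, elimination (enone transposition) and α-chlorination.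
5. Ring order: cycloheptane → cyclopentane (left half); temporary cyclopentanone (right half); after union the cyclopentanone is opened and the δ-lactone and tetrahydrofuran acetal rings close last.

## Route

**Step 1**
Reactants: 1, 3-methylcyclohex-2-en-1-one
Product: 2, 3,3-dimethyl-1-(trimethylsilyloxy)cyclohex-1-ene
Conditions: Me2CuLi, Et2O, 0 °C; then TMSCl, Et3N, 0 °C → rt
Reagents that add atoms: lithium dimethylcuprate, [Li+].C[Cu-]C (one CH3); TMSCl, C[Si](C)(C)Cl
Why: Cuprate 1,4-addition creates the gem-dimethyl carbon, and silylation traps the enolate regiospecifically on the side of the new quaternary carbon (conjugate addition/enolate trapping).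

**Step 2**
Reactants: 2
Product: 3, 5,5-dimethyl-1-(trimethylsilyloxy)bicyclo[4.1.0]heptane (racemic; its stereocentres are destroyed in step 3)
Conditions: Et2Zn, CH2I2, CH2Cl2, 0 °C → rt
Reagents that add atoms: diiodomethane, ICI (CH2)
Why: Furukawa–Simmons–Smith cyclopropanation of the electron-rich silyl enol ether.

**Step 3**
Reactants: 3
Product: 4, 4,4-dimethylcyclohept-2-en-1-one
Conditions: FeCl3, DMF, 0 °C → rt; then NaOAc, MeOH, reflux
Reagents that add atoms: none
Why: Ito–Saegusa oxidative opening of the siloxycyclopropane (internal bond cleavage to the 3-chlorocycloheptanone) followed by E1cB loss of HCl gives the ring-expanded enone with CMe2 at C4.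

**Step 4**
Reactants: 5, 4-(trimethylsilyl)but-3-yn-1-ol
Product: 6, (4-iodobut-1-yn-1-yl)trimethylsilane
Conditions: PPh3, I2, imidazole, CH2Cl2, 0 °C
Reagents that add atoms: iodine, II
Why: Appel iodination of a primary alcohol.

**Step 5**
Reactants: 4 and 6
Product: 7, triisopropyl{[(3R)-4,4-dimethyl-3-(4-trimethylsilylbut-3-yn-1-yl)cyclohept-1-en-1-yl]oxy}silane
Conditions: 6, Et2Zn (neat), cat. CuI, 50 °C, then evacuate (gives [TMSC≡C(CH2)2]2Zn); then 4, Cu(OTf)2 (2 mol%), (S,R,R)-BINOL/bis(1-phenylethyl)amine phosphoramidite (4 mol%), toluene, −30 °C; then TIPSOTf, −30 → 0 °C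
Reagents that add atoms: TIPSOTf, CC(C)[Si](C(C)C)(C(C)C)OS(=O)(=O)C(F)(F)F
Why: Cu/phosphoramidite asymmetric conjugate addition of a dialkylzinc tolerates 4,4-disubstituted cycloalkenones and sets C3 (future C3a) by catalyst control, in the same facial sense that gives (S)-3-ethylcyclohexanone (the descriptor is R here because CMe2 outranks C2); O-silylation of the zinc enolate fixes the enol regiochemistry needed for ring closure.

**Step 6**
Reactants: 7
Product: 8, {[(3R)-3-(but-3-yn-1-yl)-4,4-dimethylcyclohept-1-en-1-yl]oxy}triisopropylsilane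
Conditions: K2CO3, MeOH, rt
Reagents that add atoms: none
Why: Methanolysis removes the alkynyl TMS group selectively; the hindered TIPS enol ether survives.

**Step 7**
Reactants: 8
Product: 9, (3aR,8aR)-4,4-dimethyl-1-methylideneoctahydroazulen-8(2H)-one (cis-fused)
Conditions: Ph3PAuCl/AgBF4 (10 mol%), CH2Cl2/MeOH 10:1, 40 °C
Reagents that add atoms: none
Why: Au(I)-catalysed 5-exo-dig Conia-ene-type carbocyclisation of the silyl enol ether onto the terminal alkyne; the three-atom tether can only reach the enol face on its own side, so the ring fusion is cis (C8a set relative to C3a), and the exocyclic methylene is formed.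

**Step 8**
Reactants: 9
Product: 10, (1R,3aR,8aR)-1-hydroxy-1,4,4-trimethyloctahydroazulen-8(2H)-one (major C1 epimer shown, OH anti to the seven-membered ring; the C1 configuration is inconsequential)
Conditions: Co(acac)2 (20 mol%), PhSiH3, O2 (1 atm), THF, rt; then P(OEt)3
Reagents that add atoms: dioxygen, O=O (one O)
Why: Mukaiyama hydration (metal-hydride H-atom transfer, O2 trapping) gives the Markovnikov tertiary alcohol and turns the methylene into the C1 methyl; the neutral conditions leave the epimerisable cis ring fusion untouched.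

**Step 9**
Reactants: 10
Product: 11, (1R,3aR,8aS)-1,4,4-trimethyl-8-methylidenedecahydroazulen-1-ol
Conditions: Zn, CH2Br2, TiCl4, THF/CH2Cl2, 0 °C → rt
Reagents that add atoms: dibromomethane, BrCBr (CH2)
Why: Takai–Lombardo methylenation is non-basic, so the α-epimerisable, retro-aldol-prone β-hydroxy ketone is olefinated without loss of the cis fusion; the free tertiary OH is tolerated.

**Step 10**
Reactants: 11
Product: 12, cesium 2-oxo-2-{[(1R,3aR,8aS)-1,4,4-trimethyl-8-methylidenedecahydroazulen-1-yl]oxy}acetate
Conditions: ClC(O)CO2Me, Et3N, DMAP, CH2Cl2, 0 °C → rt; then aq. CsOH (1.0 equiv), THF, rt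
Reagents that add atoms: methyl chlorooxoacetate, COC(=O)C(Cl)=O; cesium hydroxide, [Cs+].[OH-]
Why: Acylation of the tertiary alcohol and selective saponification of the more electrophilic methyl ester give the bench-stable cesium oxalate radical precursor.

**Step 11**
Reactants: 13, (4R)-4-(tert-butyldimethylsilyloxy)cyclopent-2-en-1-one
Product: 14, (3R,4R)-4-(tert-butyldimethylsilyloxy)-3-(1,3-dioxolan-2-yl)cyclopentan-1-one (trans)
Conditions: 1,3-dioxolane (solvent), benzophenone (20 mol%), hν (350 nm), rt
Reagents that add atoms: 1,3-dioxolane, C1COCO1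
Why: Benzophenone-sensitised H-abstraction gives the 1,3-dioxolan-2-yl radical, which adds to the enone β-carbon anti to the OTBS group (radical conjugate addition), creating the future C13 stereocentre as a masked aldehyde.

**Step 12**
Reactants: 14
Product: 15, (4R)-4-(1,3-dioxolan-2-yl)cyclopent-2-en-1-one
Conditions: DBU, CH2Cl2, 0 °C
Reagents that add atoms: none
Why: E1cB loss of silanolate transposes the enone and leaves the dioxolanyl-bearing carbon as an untouched γ-stereocentre.

**Step 13**
Reactants: 15
Product: 16, (4R)-2-chloro-4-(1,3-dioxolan-2-yl)cyclopent-2-en-1-one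
Conditions: PhICl2, pyridine, CH2Cl2, 0 °C → rt
Reagents that add atoms: iodobenzene dichloride, ClI(Cl)c1ccccc1 (Cl)
Why: α-Chlorination of the enone by pyridine conjugate addition, enolate chlorination and elimination; the chlorine raises acceptor electrophilicity and later marks where the enolate must form.

**Step 14 (key step)**
Reactants: 12 and 16
Product: 17, (3R,4R)-2-chloro-4-(1,3-dioxolan-2-yl)-3-[(1R,3aR,8aS)-1,4,4-trimethyl-8-methylidenedecahydroazulen-1-yl]cyclopentan-1-one (C3/C4 trans; C2 epimers, inconsequential)
Conditions: Ir[dF(CF3)ppy]2(dtbbpy)PF6 (2 mol%), H2O (10 equiv), DME/DMF 3:1, blue LEDs, 60 °C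
Reagents that add atoms: none
Why: Photoredox decarboxylative Giese coupling. Oxidation of the oxalate and loss of 2 CO2 give the planar tertiary C8 radical, which adds to the chloroenone β-carbon anti to the dioxolanyl group (sets C14) and on the convex face of the cis-hydroazulene, anti to the C8a–C8 bond (sets the C8 quaternary centre); reduction of the α-chloro-α-acyl radical and protonation give the α-chloro ketone.

**Step 15**
Reactants: 17
Product: 18, triethyl{[(3R,4R)-4-(1,3-dioxolan-2-yl)-3-[(1S,3aR,8aS)-1,4,4-trimethyl-8-methylidenedecahydroazulen-1-yl]cyclopent-1-en-1-yl]oxy}silane (same geometry at azulenyl C1 as in 17; the descriptor changes only by CIP priority)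
Conditions: Me2CuLi, THF, −78 → −40 °C; then TESCl, Et3N, HMPA, −78 → 0 °C
Reagents that add atoms: TESCl, CC[Si](CC)(CC)Cl
Why: Reductive enolisation of the α-chloro ketone by the cuprate gives the enolate only toward C2 (which direct deprotonation would not select), and it is trapped as the TES enol ether.

**Step 16**
Reactants: 18
Product: 19, (2R,3R,4R)-4-(1,3-dioxolan-2-yl)-2-hydroxy-3-[(1R,3aR,8aS)-1,4,4-trimethyl-8-methylidenedecahydroazulen-1-yl]cyclopentan-1-one (C2 configuration inconsequential)
Conditions: DMDO (1.05 equiv), acetone/CH2Cl2, −78 °C; then AcOH/THF/H2O, rt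
Reagents that add atoms: dimethyldioxirane, CC1(C)OO1 (O)
Why: Rubottom oxidation; the electron-rich enol ether is epoxidised far faster than the 1,1-disubstituted alkene at −78 °C, anti to the bulky C3 substituent, and mild acid releases the α-hydroxy ketone with the dioxolane intact.

**Step 17**
Reactants: 19
Product: 20, (3R,4R)-3-(1,3-dioxolan-2-yl)-5-oxo-4-[(1R,3aR,8aS)-1,4,4-trimethyl-8-methylidenedecahydroazulen-1-yl]pentanoic acid (in equilibrium with its 6-hydroxy-δ-lactone ring tautomer)
Conditions: NaIO4, THF/H2O (pH 7 buffer), rt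
Reagents that add atoms: water, O (carboxyl OH); oxidant sodium periodate, [Na+].[O-]I(=O)(=O)=O
Why: Periodate cleavage of the α-ketol cuts C1–C2 to give the carboxylic acid and the C14 aldehyde at the correct oxidation levels; the alkene and acetal are inert.

**Step 18**
Reactants: 20
Product: 21, (1S,5R,6R,8R)-6-hydroxy-8-[(1R,3aR,8aS)-1,4,4-trimethyl-8-methylidenedecahydroazulen-1-yl]-2,7-dioxabicyclo[3.2.1]octan-3-one (exo lactol shown; anomers equilibrate)
Conditions: 1 M HCl/THF (1:3), 0 °C → rt
Reagents that add atoms: water, O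
Why: Acetal hydrolysis and lactolisation; the acid and the C14 aldehyde are already joined as the δ-hydroxylactone, whose OH captures the unmasked aldehyde to close the tetrahydrofuran ring, while the alternative cis-dioxabicyclo[3.3.0]octanone would force the hydroazulene onto its concave face. The bridgehead acetal configuration is dictated by the bridge.

**Step 19**
Reactants: 21
Product: 22, aplyviolene, (1S,5R,6S,8R)-3-oxo-8-[(1R,3aR,8aS)-1,4,4-trimethyl-8-methylidenedecahydroazulen-1-yl]-2,7-dioxabicyclo[3.2.1]octan-6-yl acetate
Conditions: Ac2O, pyridine, DMAP (cat.), CH2Cl2, 0 °C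
Reagents that add atoms: acetic anhydride, CC(=O)OC(C)=O
Why: O-Acylation of the equilibrating lactol occurs on the exposed exo face (anti to the lactone bridge), which is the natural acetate configuration.

## Compound list

1 | 3-methylcyclohex-2-en-1-one | CC1=CC(=O)CCC1 | starting material
2 | 3,3-dimethyl-1-(trimethylsilyloxy)cyclohex-1-ene | C[Si](C)(C)OC1=CC(C)(C)CCC1 | intermediate
3 | 5,5-dimethyl-1-(trimethylsilyloxy)bicyclo[4.1.0]heptane (racemic) | C[Si](C)(C)OC12CC1C(C)(C)CCC2 | intermediate
4 | 4,4-dimethylcyclohept-2-en-1-one | O=C1C=CC(C)(C)CCC1 | intermediate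
5 | 4-(trimethylsilyl)but-3-yn-1-ol | OCCC#C[Si](C)(C)C | starting material
6 | (4-iodobut-1-yn-1-yl)trimethylsilane | ICCC#C[Si](C)(C)C | intermediate
7 | TIPS enol ether of (3R)-4,4-dimethyl-3-(4-TMS-but-3-ynyl)cycloheptanone | CC(C)[Si](C(C)C)(C(C)C)OC1=C[C@@H](CCC#C[Si](C)(C)C)C(C)(C)CCC1 | intermediate
8 | TIPS enol ether of (3R)-3-(but-3-ynyl)-4,4-dimethylcycloheptanone | CC(C)[Si](C(C)C)(C(C)C)OC1=C[C@@H](CCC#C)C(C)(C)CCC1 | intermediate
9 | (3aR,8aR)-4,4-dimethyl-1-methylideneoctahydroazulen-8(2H)-one | O=C1CCCC(C)(C)[C@@H]2CCC(=C)[C@H]12 | intermediate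
10 | (1R,3aR,8aR)-1-hydroxy-1,4,4-trimethyloctahydroazulen-8(2H)-one | O=C1CCCC(C)(C)[C@@H]2CC[C@@](C)(O)[C@H]12 | intermediate
11 | (1R,3aR,8aS)-1,4,4-trimethyl-8-methylidenedecahydroazulen-1-ol | C=C1CCCC(C)(C)[C@@H]2CC[C@@](C)(O)[C@H]12 | intermediate
12 | cesium oxalate of 11 | C=C1CCCC(C)(C)[C@@H]2CC[C@@](C)(OC(=O)C(=O)[O-])[C@H]12.[Cs+] | intermediate
13 | (4R)-4-(tert-butyldimethylsilyloxy)cyclopent-2-en-1-one | O=C1C=C[C@H](O[Si](C)(C)C(C)(C)C)C1 | starting material
14 | (3R,4R)-4-(TBSO)-3-(1,3-dioxolan-2-yl)cyclopentan-1-one | O=C1C[C@H]([C@H](O[Si](C)(C)C(C)(C)C)C1)C2OCCO2 | intermediate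
15 | (4R)-4-(1,3-dioxolan-2-yl)cyclopent-2-en-1-one | O=C1C[C@H](C=C1)C2OCCO2 | intermediate
16 | (4R)-2-chloro-4-(1,3-dioxolan-2-yl)cyclopent-2-en-1-one | O=C1C[C@H](C=C1Cl)C2OCCO2 | intermediate
17 | coupled α-chloro ketone (C2 unspecified) | C=C1CCCC(C)(C)[C@@H]2CC[C@@](C)([C@@H]3C(Cl)C(=O)C[C@H]3C4OCCO4)[C@H]12 | intermediate
18 | TES enol ether | C=C1CCCC(C)(C)[C@@H]2CC[C@@](C)([C@@H]3C=C(O[Si](CC)(CC)CC)C[C@H]3C4OCCO4)[C@H]12 | intermediate
19 | α-hydroxy ketone | C=C1CCCC(C)(C)[C@@H]2CC[C@@](C)([C@@H]3[C@@H](O)C(=O)C[C@H]3C4OCCO4)[C@H]12 | intermediate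
20 | aldehyde-acid | C=C1CCCC(C)(C)[C@@H]2CC[C@@](C)([C@H](C=O)[C@@H](CC(=O)O)C3OCCO3)[C@H]12 | intermediate
21 | bicyclic lactol | C=C1CCCC(C)(C)[C@@H]2CC[C@@](C)([C@@H]3[C@@H]4OC(=O)C[C@H]3[C@H](O)O4)[C@H]12 | intermediate
22 | aplyviolene | C=C1CCCC(C)(C)[C@@H]2CC[C@@](C)([C@@H]3[C@@H]4OC(=O)C[C@H]3[C@H](OC(C)=O)O4)[C@H]12 | target

## Summary

Total steps: 19.
Longest linear sequence: 15 (steps 1–3, 5–10, 14–19).

Steps most likely to fail, each with a fallback that changes the approach:

1. **Step 14 (radical fragment coupling).** The yield and facial selectivity of a hindered tertiary radical adding next to a ring substituent are the main risk. Fallback: generate the same C8 radical by metal-hydride H-atom transfer (Fe(acac)3/PhSiH3) directly from alkene 9 in the presence of 16, keeping the C8 ketone and deferring the methylenation until after enol-silane formation. This removes steps 8–10 and changes the radical precursor and step order.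

2. **Step 5 (asymmetric conjugate addition to the neopentyl β-carbon with a functionalised zinc reagent and silyl trapping).** Reactivity and ee on this hindered cycloheptenone are uncertain. Fallback: build the cyclopentane racemically by a TiCl4-promoted [3+2] allenylsilane annulation of enone 4 with 1-methyl-1-(trimethylsilyl)allene (cis-fused; protodesilylate, then hydrate the C1-methyl alkene to rac-10), and let enantiopure 16 resolve the material in step 14 as separable diastereomers.

3. **Steps 18–19 (bicyclisation and anomeric acetate).** The free dialdehyde-acid can epimerise at C13/C14 or close to the isomeric [3.3.0] lactone, and the acetate may form as an anomeric mixture. Fallback: lock the lactol as the anomeric fluoride (DAST), purify the configurationally fixed [3.2.1] fluoride, and introduce the acetate by Lewis-acid-mediated substitution (BF3·OEt2/AcOH) from the exo face, replacing acylation of an equilibrating lactol with substitution on a locked bicycle.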